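**Plan**

1. Retrosynthesis: the four silyl ethers are removed last. Ring C (O1, C2, C3, C4, C4a, C8a) is an indan-1-one ring with one oxygen inserted between the aryl carbon C8a and C2, and C8a lies para to the C6 methoxy oxygen, so it can migrate to oxygen. The C8a–O1 and C2–OH bonds are therefore cut back to a 3-hydroperoxyindan-1-one.
2. The hydroperoxide is traced to the 3-hydroxyindanone, its C2–C3 bond (indanone numbering) to an aldol of a 2-acylbenzaldehyde, and the aryl–acyl bond to a fully substituted aryllithium (ring A) and a β-silyloxy Weinreb amide (C4, C3, C9 and the 4-hydroxyphenyl ring).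
3. Forward: ring A is elaborated from methyl 3,5-dihydroxy-4-methoxybenzoate (ortho-lithiation/methylation, bromination) and the side chain is made separately. The two are joined by ketone synthesis, the five-membered carbocycle closes by aldol, and ring C then arises by oxygen insertion (ring expansion), not by cyclisation.
4. Stereochemistry: C9 comes from asymmetric transfer hydrogenation, C3 from 1,2-induction by C9 in the aldol closure, and C2 from lactol equilibration trans to the C3 substituent. The hydroperoxide carbon is a sacrificial centre.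

Key step: step 14

Remark: target numbering follows chroman-4-one with C9 the carbinol carbon on C3; the target is (2S,3R,9S). The ring carbon that carries the side chain keeps one spatial arrangement throughout; its descriptor is 2S in indanones 18 and 19 and 3R in chromanones 20 and 21 only because numbering and substituent priorities change.
Remark: the carbinol/hydroperoxide carbon of 18 and 19 is written as the trans epimer expected to predominate; the cis epimer would be carried along, because this centre is erased in step 14.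
Remark: methyl 3,5-dihydroxy-4-methoxybenzoate (methyl 4-O-methylgallate) is taken as a purchasable starting material.
Abbreviations in names: TBSO = tert-butyldimethylsilyloxy, MOM = methoxymethyl, TES = triethylsilyl.

**Route**

Step 1
Reactants: 1 methyl 3,5-dihydroxy-4-methoxybenzoate
Product: 2 methyl 4-methoxy-3,5-bis(methoxymethoxy)benzoate
Conditions: MOMCl, i-Pr2NEt, CH2Cl2, 0 °C to rt
Reagents that add atoms: chloromethyl methyl ether, COCCl
Why: Base-mediated O-alkylation of the two equivalent phenols (MOM ether formation) should be clean, and the acetal ethers are chosen because they direct and stabilise the ortho-lithiations that follow.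

Step 2
Reactants: 2 methyl 4-methoxy-3,5-bis(methoxymethoxy)benzoate
Product: 3 [4-methoxy-3,5-bis(methoxymethoxy)phenyl]methanol
Conditions: LiAlH4, THF, 0 °C
Reagents that add atoms: none
Why: Hydride reduction of the ester gives the benzylic alcohol, which serves as a second ortho-directing group and as a masked aldehyde, while MOM ethers are inert to LiAlH4.

Step 3
Reactants: 3 [4-methoxy-3,5-bis(methoxymethoxy)phenyl]methanol
Product: 5 [4-methoxy-3,5-bis(methoxymethoxy)-2-methylphenyl]methanol, via dilithio alkoxide 4 (not isolated)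
Conditions: n-BuLi (2.3 equiv), THF, 0 °C; then MeI, −78 to 0 °C; H2O
Reagents that add atoms: iodomethane, CI
Why: Directed ortho-metalation, in which the benzylic lithium alkoxide and the neighbouring OMOM group together direct n-BuLi to the ring C–H between them (the two such positions are equivalent), followed by C-methylation of the aryllithium, which is faster than O-methylation of the alkoxide at low temperature.

Step 4
Reactants: 5 [4-methoxy-3,5-bis(methoxymethoxy)-2-methylphenyl]methanol
Product: 6 [2-bromo-4-methoxy-3,5-bis(methoxymethoxy)-6-methylphenyl]methanol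
Conditions: NBS, MeCN, 0 °C
Reagents that add atoms: N-bromosuccinimide, O=C1CCC(=O)N1Br
Why: Electrophilic aromatic bromination should occur only at the single free ring position, which is ortho to one OMOM group and para to the other.

Step 5
Reactants: 7 ethyl 3-(4-hydroxyphenyl)-3-oxopropanoate
Product: 8 ethyl 3-[4-(TBSO)phenyl]-3-oxopropanoate
Conditions: TBSCl, imidazole, DMF, rt
Reagents that add atoms: tert-butyldimethylsilyl chloride, CC(C)(C)[Si](C)(C)Cl
Why: Imidazole-promoted silylation masks the acidic phenol before the hydride-transfer and organometallic steps and leaves the β-keto ester untouched.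

Step 6
Reactants: 8 ethyl 3-[4-(TBSO)phenyl]-3-oxopropanoate
Product: 9 ethyl (S)-3-[4-(TBSO)phenyl]-3-hydroxypropanoate
Conditions: RuCl[(S,S)-TsDPEN](p-cymene) (1 mol %), HCO2H/Et3N (5:2), 30 °C
Reagents that add atoms: none
Why: Noyori–Ikariya asymmetric transfer hydrogenation of the aryl ketone, in which the (S,S)-diamine ligand delivers hydride to the carbonyl face that gives the (S)-benzylic alcohol (the aryl group being held by a CH–π contact to the cymene ligand), sets C9.

Step 7
Reactants: 9 ethyl (S)-3-[4-(TBSO)phenyl]-3-hydroxypropanoate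
Product: 10 ethyl (S)-3-(TBSO)-3-[4-(TBSO)phenyl]propanoate
Conditions: TBSCl, imidazole, DMF, rt
Reagents that add atoms: tert-butyldimethylsilyl chloride, CC(C)(C)[Si](C)(C)Cl
Why: Silylation of the secondary alcohol gives a non-chelating TBS ether that should withstand the organolithium, base and mild acid used later, without touching the stereocentre.

Step 8
Reactants: 10 ethyl (S)-3-(TBSO)-3-[4-(TBSO)phenyl]propanoate
Product: 11 (S)-3-(TBSO)-3-[4-(TBSO)phenyl]-N-methoxy-N-methylpropanamide
Conditions: MeNH(OMe)·HCl, i-PrMgCl, THF, −20 °C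
Reagents that add atoms: N,O-dimethylhydroxylamine hydrochloride, CNOC.Cl
Why: Weinreb amide formation by aminolysis of the ester with the magnesium amide made in the flask proceeds at low temperature without β-elimination of the silyloxy group and prepares the acyl unit for a single addition.

Step 9
Reactants: 6 [2-bromo-4-methoxy-3,5-bis(methoxymethoxy)-6-methylphenyl]methanol; 11 (S)-3-(TBSO)-3-[4-(TBSO)phenyl]-N-methoxy-N-methylpropanamide
Product: 14 (S)-3-(TBSO)-3-[4-(TBSO)phenyl]-1-[2-(hydroxymethyl)-5-methoxy-4,6-bis(methoxymethoxy)-3-methylphenyl]propan-1-one, via aryllithium alkoxide 12 (not isolated), via lithium hemiaminal adduct 13 (not isolated)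
Conditions: 6, n-BuLi (2.1 equiv), THF, −78 °C; then 11, −78 to −30 °C; AcOH, then H2O
Reagents that add atoms: none
Why: Deprotonation of the hydroxyl and bromine–lithium exchange give an aryllithium chelated by the alkoxide and the OMOM group, and its addition to the Weinreb amide stops at the chelated tetrahedral adduct, which releases the ketone only on work-up (Weinreb ketone synthesis), C9 being unaffected.

Step 10
Reactants: 14 (S)-3-(TBSO)-3-[4-(TBSO)phenyl]-1-[2-(hydroxymethyl)-5-methoxy-4,6-bis(methoxymethoxy)-3-methylphenyl]propan-1-one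
Product: 15 2-{(S)-3-(TBSO)-3-[4-(TBSO)phenyl]propanoyl}-4-methoxy-3,5-bis(methoxymethoxy)-6-methylbenzaldehyde
Conditions: Dess–Martin periodinane, NaHCO3, CH2Cl2, 0 °C to rt
Reagents that add atoms: none
Why: Dess–Martin oxidation of the primary benzylic alcohol (reacting through the open hydroxy ketone form of any cyclic hemiketal) gives the 2-acylbenzaldehyde under buffered conditions that spare the MOM ethers, the silyl ethers and the β-silyloxy ketone.

Step 11
Reactants: 15 2-{(S)-3-(TBSO)-3-[4-(TBSO)phenyl]propanoyl}-4-methoxy-3,5-bis(methoxymethoxy)-6-methylbenzaldehyde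
Product: 16 2-{(S)-3-(TBSO)-3-[4-(TBSO)phenyl]propanoyl}-4-methoxy-6-methyl-3,5-bis(triethylsilyloxy)benzaldehyde
Conditions: Et3SiOTf, 2,2′-bipyridyl, CH2Cl2, 0 °C to rt; then H2O
Reagents that add atoms: triethylsilyl trifluoromethanesulfonate, CC[Si](CC)(CC)OS(=O)(=O)C(F)(F)F
Why: Silyl triflate–2,2′-bipyridyl exchange of aromatic MOM ethers, in which the bipyridyl-bound silyl cation activates the acetal and the phenol oxygen is handed over directly as its triethylsilyl ether, is non-acidic and should leave the TBS ethers, the ketone and C9 alone, the aldehyde being returned on aqueous work-up.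

Step 12
Reactants: 16 2-{(S)-3-(TBSO)-3-[4-(TBSO)phenyl]propanoyl}-4-methoxy-6-methyl-3,5-bis(triethylsilyloxy)benzaldehyde
Product: 18 (2S,3R)-2-{(S)-(TBSO)[4-(TBSO)phenyl]methyl}-3-hydroxy-6-methoxy-4-methyl-5,7-bis(triethylsilyloxy)indan-1-one, via lithium Z-enolate 17 (not isolated)
Conditions: LiN(SiMe3)2 (1.05 equiv), THF, −78 °C; AcOH, −78 °C
Reagents that add atoms: none
Why: Intramolecular aldol addition of the kinetic lithium enolate to the neighbouring aldehyde, a 5-(enolendo)-exo-trig closure familiar from 2-acylbenzaldehydes, forms the indanone; the new C2 centre is set by 1,2-induction from C9, the enolate reacting on the face opposite the C9 aryl group with C9–H eclipsing the enolate double bond (allylic strain), and the C3 carbinol, expected trans, is of no consequence.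

Step 13
Reactants: 18 (2S,3R)-2-{(S)-(TBSO)[4-(TBSO)phenyl]methyl}-3-hydroxy-6-methoxy-4-methyl-5,7-bis(triethylsilyloxy)indan-1-one
Product: 19 (2S,3R)-2-{(S)-(TBSO)[4-(TBSO)phenyl]methyl}-3-hydroperoxy-6-methoxy-4-methyl-5,7-bis(triethylsilyloxy)indan-1-one
Conditions: 50% aq. H2O2 (20 equiv), TsOH·H2O (10 mol %), THF, 0 °C
Reagents that add atoms: hydrogen peroxide, OO
Why: Acid-catalysed exchange of a benzylic hydroxyl for hydroperoxide (perhydrolysis through the benzylic cation, which the para methoxy group stabilises) should give the hydroperoxide with H2O2 adding anti to the C2 substituent; either C3 epimer serves, and C2 and C9 are not involved.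

Step 14
Reactants: 19 (2S,3R)-2-{(S)-(TBSO)[4-(TBSO)phenyl]methyl}-3-hydroperoxy-6-methoxy-4-methyl-5,7-bis(triethylsilyloxy)indan-1-one
Product: 20 (2S,3R)-3-{(S)-(TBSO)[4-(TBSO)phenyl]methyl}-2-hydroxy-6-methoxy-8-methyl-5,7-bis(triethylsilyloxy)chroman-4-one
Conditions: CF3CO2H (0.3 equiv), CH2Cl2 saturated with H2O, −20 to 0 °C; NaHCO3 quench
Reagents that add atoms: water, O
Why: Proposed new method: protonation of the outer peroxide oxygen and loss of water are concerted with a 1,2-shift of the aryl carbon (indanone C3a, the future C8a) from carbon to the inner oxygen, and the cyclic oxocarbenium ion O1=C2 is then hydrated; the closest known reaction type is the Hock rearrangement of cumene, tetralin and indane hydroperoxides, which has not been shown on a 3-hydroperoxyindan-1-one. Ring C is not closed by cyclisation but arises by one-atom ring expansion of the five-membered carbocycle, the inserted oxygen becoming O1 and the six-membered lactol forming when water adds to C2. The only new stereocentre is the lactol carbon C2, whose hydroxyl should settle trans to the C3 side chain by ring–chain equilibration, while C3 and C9 are untouched and the former hydroperoxide carbon passes through a planar cation, so its configuration does not matter. The step needs aryl migration in preference to hydride or C2-alkyl migration, which the para C6 methoxy group on the electron-rich ring secures, and the site of the new C–O bond is fixed by the carbon skeleton itself. It also needs water capture to outrun loss of H3 from the oxocarbenium ion and later dehydration of the lactol (both lead to the chromone), for which substoichiometric acid, low temperature and wet solvent are chosen.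

Step 15
Reactants: 20 (2S,3R)-3-{(S)-(TBSO)[4-(TBSO)phenyl]methyl}-2-hydroxy-6-methoxy-8-methyl-5,7-bis(triethylsilyloxy)chroman-4-one
Product: 21 (2S,3R)-2,5,7-trihydroxy-3-[(S)-hydroxy(4-hydroxyphenyl)methyl]-6-methoxy-8-methylchroman-4-one
Conditions: Bu4NF, AcOH (1:1, 6 equiv), THF, 0 °C to rt
Reagents that add atoms: none
Why: Fluoride-induced cleavage of the two aryl TES ethers, the aryl TBS ether and the secondary TBS ether, with acetic acid buffering the phenoxides and the lactol, should release the target without retro-aldol cleavage, epimerisation at C3 or dehydration to the chromone.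

**Compound list**

1 | methyl 3,5-dihydroxy-4-methoxybenzoate | COC(=O)c1cc(O)c(OC)c(O)c1 | starting material
2 | methyl 4-methoxy-3,5-bis(methoxymethoxy)benzoate | COC(=O)c1cc(OCOC)c(OC)c(OCOC)c1 | intermediate
3 | [4-methoxy-3,5-bis(methoxymethoxy)phenyl]methanol | OCc1cc(OCOC)c(OC)c(OCOC)c1 | intermediate
4 | lithium [2-lithio-4-methoxy-3,5-bis(methoxymethoxy)phenyl]methanolate (dilithio alkoxide) | [Li]OCc1cc(OCOC)c(OC)c(OCOC)c1[Li] | intermediate
5 | [4-methoxy-3,5-bis(methoxymethoxy)-2-methylphenyl]methanol | OCc1cc(OCOC)c(OC)c(OCOC)c1C | intermediate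
6 | [2-bromo-4-methoxy-3,5-bis(methoxymethoxy)-6-methylphenyl]methanol | OCc1c(Br)c(OCOC)c(OC)c(OCOC)c1C | intermediate
7 | ethyl 3-(4-hydroxyphenyl)-3-oxopropanoate | CCOC(=O)CC(=O)c1ccc(O)cc1 | starting material
8 | ethyl 3-[4-(tert-butyldimethylsilyloxy)phenyl]-3-oxopropanoate | CCOC(=O)CC(=O)c1ccc(O[Si](C)(C)C(C)(C)C)cc1 | intermediate
9 | ethyl (S)-3-[4-(tert-butyldimethylsilyloxy)phenyl]-3-hydroxypropanoate | CCOC(=O)C[C@H](O)c1ccc(O[Si](C)(C)C(C)(C)C)cc1 | intermediate
10 | ethyl (S)-3-(tert-butyldimethylsilyloxy)-3-[4-(tert-butyldimethylsilyloxy)phenyl]propanoate | CCOC(=O)C[C@H](O[Si](C)(C)C(C)(C)C)c1ccc(O[Si](C)(C)C(C)(C)C)cc1 | intermediate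
11 | (S)-3-(tert-butyldimethylsilyloxy)-3-[4-(tert-butyldimethylsilyloxy)phenyl]-N-methoxy-N-methylpropanamide | CON(C)C(=O)C[C@H](O[Si](C)(C)C(C)(C)C)c1ccc(O[Si](C)(C)C(C)(C)C)cc1 | intermediate
12 | lithium [2-lithio-4-methoxy-3,5-bis(methoxymethoxy)-6-methylphenyl]methanolate (aryllithium alkoxide) | [Li]OCc1c([Li])c(OCOC)c(OC)c(OCOC)c1C | intermediate
13 | dilithium salt of the tetrahedral adduct of 12 and 11 (N-methoxy-N-methyl hemiaminal; hemiaminal carbon unassigned, side-chain carbinol S) | [Li]OCc1c(C)c(OCOC)c(OC)c(OCOC)c1C(O[Li])(N(C)OC)C[C@H](O[Si](C)(C)C(C)(C)C)c1ccc(O[Si](C)(C)C(C)(C)C)cc1 | intermediate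
14 | (S)-3-(TBSO)-3-[4-(TBSO)phenyl]-1-[2-(hydroxymethyl)-5-methoxy-4,6-bis(methoxymethoxy)-3-methylphenyl]propan-1-one (may exist partly as its cyclic hemiketal) | OCc1c(C)c(OCOC)c(OC)c(OCOC)c1C(=O)C[C@H](O[Si](C)(C)C(C)(C)C)c1ccc(O[Si](C)(C)C(C)(C)C)cc1 | intermediate
15 | 2-{(S)-3-(TBSO)-3-[4-(TBSO)phenyl]propanoyl}-4-methoxy-3,5-bis(methoxymethoxy)-6-methylbenzaldehyde | O=Cc1c(C)c(OCOC)c(OC)c(OCOC)c1C(=O)C[C@H](O[Si](C)(C)C(C)(C)C)c1ccc(O[Si](C)(C)C(C)(C)C)cc1 | intermediate
16 | 2-{(S)-3-(TBSO)-3-[4-(TBSO)phenyl]propanoyl}-4-methoxy-6-methyl-3,5-bis(triethylsilyloxy)benzaldehyde | O=Cc1c(C)c(O[Si](CC)(CC)CC)c(OC)c(O[Si](CC)(CC)CC)c1C(=O)C[C@H](O[Si](C)(C)C(C)(C)C)c1ccc(O[Si](C)(C)C(C)(C)C)cc1 | intermediate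
17 | lithium (Z)-enolate of keto aldehyde 16 | O=Cc1c(C)c(O[Si](CC)(CC)CC)c(OC)c(O[Si](CC)(CC)CC)c1/C(O[Li])=C/[C@H](O[Si](C)(C)C(C)(C)C)c1ccc(O[Si](C)(C)C(C)(C)C)cc1 | intermediate
18 | (2S,3R)-2-{(S)-(TBSO)[4-(TBSO)phenyl]methyl}-3-hydroxy-6-methoxy-4-methyl-5,7-bis(triethylsilyloxy)indan-1-one | COc1c(O[Si](CC)(CC)CC)c(C)c2c(c1O[Si](CC)(CC)CC)C(=O)[C@H]([C@H](O[Si](C)(C)C(C)(C)C)c1ccc(O[Si](C)(C)C(C)(C)C)cc1)[C@H]2O | intermediate
19 | (2S,3R)-2-{(S)-(TBSO)[4-(TBSO)phenyl]methyl}-3-hydroperoxy-6-methoxy-4-methyl-5,7-bis(triethylsilyloxy)indan-1-one | COc1c(O[Si](CC)(CC)CC)c(C)c2c(c1O[Si](CC)(CC)CC)C(=O)[C@H]([C@H](O[Si](C)(C)C(C)(C)C)c1ccc(O[Si](C)(C)C(C)(C)C)cc1)[C@H]2OO | intermediate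
20 | (2S,3R)-3-{(S)-(TBSO)[4-(TBSO)phenyl]methyl}-2-hydroxy-6-methoxy-8-methyl-5,7-bis(triethylsilyloxy)chroman-4-one | COc1c(O[Si](CC)(CC)CC)c(C)c2c(c1O[Si](CC)(CC)CC)C(=O)[C@H]([C@H](O[Si](C)(C)C(C)(C)C)c1ccc(O[Si](C)(C)C(C)(C)C)cc1)[C@@H](O)O2 | intermediate
21 | (2S,3R)-2,5,7-trihydroxy-3-[(S)-hydroxy(4-hydroxyphenyl)methyl]-6-methoxy-8-methylchroman-4-one (CNP0141808.1) | COc1c(O)c(C)c2c(c1O)C(=O)[C@H]([C@H](O)c1ccc(O)cc1)[C@@H](O)O2 | target

**Step count and risks**

Total step count: 15. Longest linear sequence: 11 steps (steps 1–4 and 9–15; the side-chain branch, steps 5–8 and 9–15, is equally long).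

The three steps most likely to fail:

Step 14 (oxygen insertion). The aryl carbon may migrate too slowly because of the ortho carbonyl group, so that hydride shift to the indane-1,3-dione or acid-induced loss of silyl groups competes; alternatively the oxocarbenium ion may lose H3, or the lactol may dehydrate, and the material ends as the chromone. The fallback uses known chemistry, sets out from 16 and returns at 20. The aldehyde of 16 is subjected to Baeyer–Villiger (Dakin-type) oxidation with mCPBA and NaHCO3 in CH2Cl2 at 0 °C, in which the same electron-rich aryl carbon migrates to oxygen, to give the aryl formate F1. Treatment of the aryl formate F1 with LiN(SiMe3)2 in THF at −78 °C then brings about intramolecular Claisen-type formyl transfer (the first stage of a Baker–Venkataraman rearrangement): the ketone enolate adds to the formate carbonyl and closes the six-membered lactol directly, delivering 20 after a buffered quench.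

Step 13 (hydroxyl to hydroperoxide exchange). Ionisation at C3 may be retarded by the ortho carbonyl group, so that the acid needed causes dehydration to the indenone, ionisation at C9 or cleavage of silyl ethers before perhydrolysis takes place. The fallback sets out from 18 and returns at 19. The hydroxyl is exchanged for bromide under neutral Appel conditions (CBr4, PPh3, CH2Cl2, 0 °C) to give the 3-bromoindanone F2 as a mixture of C3 epimers. Silver-assisted perhydrolysis of the 3-bromoindanone F2 (AgOCOCF3, anhydrous H2O2 in Et2O, 0 °C) then replaces bromide by OOH without added Brønsted acid and gives 19.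

Step 12 (aldol ring closure). The lithium enolate may expel silanolate from C9 (enone formation) or accept the neighbouring aryl silyl group on oxygen, and facial selectivity at C2 may be poor. The fallback sets out from 16 and returns at 18. A one-pot enol silane formation–Mukaiyama aldol (Me3SiOTf, i-Pr2NEt, CH2Cl2, −78 °C) converts the ketone into its silyl enol ether and activates the aldehyde, so that the ring closes through an open, Lewis-acid-mediated transition state without a basic enolate, giving the O-trimethylsilyl ether F3. The O-trimethylsilyl ether F3 is cleaved to 18 by brief exposure to AcOH in wet THF, the secondary trimethylsilyl ether being far more labile than the aryl TES and the TBS ethers.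

**Further compounds**

F1 | step 14 | 2-{(S)-3-(TBSO)-3-[4-(TBSO)phenyl]propanoyl}-4-methoxy-6-methyl-3,5-bis(triethylsilyloxy)phenyl formate | O=COc1c(C)c(O[Si](CC)(CC)CC)c(OC)c(O[Si](CC)(CC)CC)c1C(=O)C[C@H](O[Si](C)(C)C(C)(C)C)c1ccc(O[Si](C)(C)C(C)(C)C)cc1
F2 | step 13 | 3-bromo analogue of 18 (3-bromo-2-{(S)-(TBSO)[4-(TBSO)phenyl]methyl}-6-methoxy-4-methyl-5,7-bis(triethylsilyloxy)indan-1-one, C3 epimers) | COc1c(O[Si](CC)(CC)CC)c(C)c2c(c1O[Si](CC)(CC)CC)C(=O)[C@H]([C@H](O[Si](C)(C)C(C)(C)C)c1ccc(O[Si](C)(C)C(C)(C)C)cc1)C2Br
F3 | step 12 | 3-O-trimethylsilyl ether of hydroxyindanone 18 | COc1c(O[Si](CC)(CC)CC)c(C)c2c(c1O[Si](CC)(CC)CC)C(=O)[C@H]([C@H](O[Si](C)(C)C(C)(C)C)c1ccc(O[Si](C)(C)C(C)(C)C)cc1)[C@H]2O[Si](C)(C)C
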